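**Strategy.** The chain is numbered C1 (benzylic CH2) to C13, with the acetate on C2 and the ketone at C8. The route rests on the C8 carbonyl being isolated between the unbranched methylenes C7 and C9, remote from the C2 stereocentre and the resorcinol ring, so that it can be cut into 1-iodopentane, carbon monoxide and a C7 alkylborane. One light-assisted palladium-catalysed carbonylative coupling forms the C7–C8 and C8–C9 bonds and delivers the ketone unmasked. Its precursor is the B-alkyl-9-BBN of (R)-1-[3,5-bis(benzyloxy)phenyl]hept-6-en-2-yl acetate, whose stereocentre comes from (S)-epichlorohydrin through two copper-catalysed Grignard epoxide openings.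

Key step: step 6

Remark: 1,3-bis(benzyloxy)-5-bromobenzene, (S)-epichlorohydrin, but-3-en-1-ylmagnesium bromide (THF solution), 9-BBN, 1-iodopentane and CO are assumed to be purchasable.

Remark: in compound 9 the boron sits in the intact 9-borabicyclo[3.3.1]nonane cage, that is a cyclooctane-1,5-diyl unit with eight carbons and two three-carbon bridges.

**Step 1**
Reactants: 1 1,3-bis(benzyloxy)-5-bromobenzene; 2 (S)-epichlorohydrin
Product: 4 (S)-1-[3,5-bis(benzyloxy)phenyl]-3-chloropropan-2-ol, via arylmagnesium bromide 3 (not isolated)
Conditions: Mg, I2 (cat.), THF, 50 °C; then CuI (10 mol%), 2 (1.2 equiv), THF, −30 → 0 °C; aq. NH4Cl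
Reagents that add atoms: none
Why: Grignard formation followed by copper-catalysed SN2 opening of the epoxide at its unsubstituted ring carbon, which is faster than displacement of the primary chloride, forms the aryl–C1 bond without touching the stereocentre of 2, so its configuration passes unchanged into 4.

**Step 2**
Reactants: 4 (S)-1-[3,5-bis(benzyloxy)phenyl]-3-chloropropan-2-ol
Product: 5 (S)-2-[3,5-bis(benzyloxy)benzyl]oxirane
Conditions: NaOH, MeOH/THF, 0 °C → rt
Reagents that add atoms: none
Why: Intramolecular Williamson etherification (3-exo-tet attack of the alkoxide on the primary chloride) closes the oxirane without breaking a bond at the stereocentre, so (S)-4 should give (S)-5.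

**Step 3**
Reactants: 5 (S)-2-[3,5-bis(benzyloxy)benzyl]oxirane; 6 but-3-en-1-ylmagnesium bromide
Product: 7 (R)-1-[3,5-bis(benzyloxy)phenyl]hept-6-en-2-ol
Conditions: 6 (1.5 equiv), CuI (10 mol%), THF, −30 → 0 °C; aq. NH4Cl
Reagents that add atoms: none
Why: Copper-catalysed Grignard opening of a monosubstituted epoxide (SN2 at the unhindered ring CH2) forms the C3–C4 bond and leaves the C2–O bond intact, so the configuration is retained and the descriptor changes from S to R only because the CIP order of the two methylene arms is reversed.

**Step 4**
Reactants: 7 (R)-1-[3,5-bis(benzyloxy)phenyl]hept-6-en-2-ol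
Product: 8 (R)-1-[3,5-bis(benzyloxy)phenyl]hept-6-en-2-yl acetate
Conditions: Ac2O, pyridine, DMAP (cat.), CH2Cl2, 0 °C → rt
Reagents that add atoms: acetic anhydride, CC(=O)OC(C)=O
Why: DMAP-catalysed O-acetylation of the secondary alcohol takes place at oxygen only, so C2 is not affected.

**Step 5**
Reactants: 8 (R)-1-[3,5-bis(benzyloxy)phenyl]hept-6-en-2-yl acetate
Product: 9 (R)-1-[3,5-bis(benzyloxy)phenyl]-7-(9-borabicyclo[3.3.1]nonan-9-yl)heptan-2-yl acetate, handled as an air-free benzene solution
Conditions: 9-BBN (1.05 equiv), THF, 0 °C → rt, argon; THF exchanged for benzene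
Reagents that add atoms: 9-borabicyclo[3.3.1]nonane (9-BBN), B1C2CCCC1CCC2
Why: Brown hydroboration with the hindered dialkylborane 9-BBN should place boron on the terminal carbon C7 of the monosubstituted alkene with very high anti-Markovnikov selectivity, while the acetate and benzyl ethers are inert to this reagent at room temperature.

**Step 6**
Reactants: 9 (R)-1-[3,5-bis(benzyloxy)phenyl]-7-(9-borabicyclo[3.3.1]nonan-9-yl)heptan-2-yl acetate; 10 1-iodopentane; 11 carbon monoxide
Product: 12 (R)-1-[3,5-bis(benzyloxy)phenyl]-8-oxotridecan-2-yl acetate
Conditions: Pd(PPh3)4 (3 mol%), K3PO4 (3 equiv), CO (1 atm), benzene, hν (tungsten lamp), rt; pH 7 aqueous work-up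
Reagents that add atoms: none
Why: Under irradiation the zerovalent palladium complex reduces iodide 10 by one electron, the pentyl radical so formed adds to CO to make the C8–C9 bond, and the hexanoyl radical is caught by the iodopalladium species of monovalent palladium to give an acylpalladium iodide of divalent palladium; transmetalation from the phosphate-bound borate of 9 then delivers the C7 alkyl group, and reductive elimination forms the C7–C8 bond and returns zerovalent palladium. The closest known reaction type is the light-assisted carbonylative Suzuki–Miyaura coupling of iodoalkanes with 9-alkyl-9-BBN reagents to give unsymmetrical dialkyl ketones. No ring is closed and no stereocentre is created, and C2 lies five methylenes from the reacting carbon and is not touched. The step needs the crossed ketone in preference to direct alkyl–alkyl coupling, symmetrical ketones and alkene formation; this is secured because only the iodide enters the radical carbonylation, which is faster than beta-hydride loss from an alkylpalladium species, and only the borane transmetalates, its primary exocyclic B–C bond migrating in preference to the two secondary cage B–C bonds. Solid K3PO4 in benzene at room temperature should leave the acetate and benzyl ethers intact, and complete hydroboration in step 5 removes the alkene that could otherwise trap radicals.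

**Step 7**
Reactants: 12 (R)-1-[3,5-bis(benzyloxy)phenyl]-8-oxotridecan-2-yl acetate
Product: 13 (R)-1-(3,5-dihydroxyphenyl)-8-oxotridecan-2-yl acetate (target)
Conditions: H2 (1 atm), 10% Pd/C, EtOAc, rt
Reagents that add atoms: none
Why: Palladium-catalysed hydrogenolysis cleaves the two benzylic C–O bonds of the aryl benzyl ethers, whereas the dialkyl ketone and the non-benzylic secondary acetate are inert at one atmosphere in a neutral solvent, so the C2 configuration is unchanged.

**Compound list**
1 | 1,3-bis(benzyloxy)-5-bromobenzene | Brc1cc(OCc2ccccc2)cc(OCc2ccccc2)c1 | starting material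
2 | (S)-epichlorohydrin, (S)-2-(chloromethyl)oxirane | ClC[C@@H]1CO1 | starting material
3 | 3,5-bis(benzyloxy)phenylmagnesium bromide | Br[Mg]c1cc(OCc2ccccc2)cc(OCc2ccccc2)c1 | intermediate
4 | (S)-1-[3,5-bis(benzyloxy)phenyl]-3-chloropropan-2-ol | ClC[C@@H](O)Cc1cc(OCc2ccccc2)cc(OCc2ccccc2)c1 | intermediate
5 | (S)-2-[3,5-bis(benzyloxy)benzyl]oxirane | C1[C@@H](O1)Cc2cc(OCc3ccccc3)cc(OCc3ccccc3)c2 | intermediate
6 | but-3-en-1-ylmagnesium bromide | C=CCC[Mg]Br | starting material
7 | (R)-1-[3,5-bis(benzyloxy)phenyl]hept-6-en-2-ol | C=CCCC[C@@H](O)Cc1cc(OCc2ccccc2)cc(OCc2ccccc2)c1 | intermediate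
8 | (R)-1-[3,5-bis(benzyloxy)phenyl]hept-6-en-2-yl acetate | C=CCCC[C@H](Cc1cc(OCc2ccccc2)cc(OCc2ccccc2)c1)OC(C)=O | intermediate
9 | (R)-1-[3,5-bis(benzyloxy)phenyl]-7-(9-borabicyclo[3.3.1]nonan-9-yl)heptan-2-yl acetate | C1CCC2CCCC1B2CCCCC[C@H](Cc3cc(OCc4ccccc4)cc(OCc4ccccc4)c3)OC(C)=O | intermediate
10 | 1-iodopentane | CCCCCI | starting material
11 | carbon monoxide | [C-]#[O+] | starting material
12 | (R)-1-[3,5-bis(benzyloxy)phenyl]-8-oxotridecan-2-yl acetate | CCCCCC(=O)CCCCC[C@H](Cc1cc(OCc2ccccc2)cc(OCc2ccccc2)c1)OC(C)=O | intermediate
13 | (R)-1-(3,5-dihydroxyphenyl)-8-oxotridecan-2-yl acetate | CCCCCC(=O)CCCCC[C@H](Cc1cc(O)cc(O)c1)OC(C)=O | target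

**Step count.** Total: 7 steps. Longest linear sequence: 7 steps (1 to 13).

**Steps most likely to fail**

Step 6. The three-component union may be outpaced by direct alkyl–alkyl coupling, by reduction of the iodide or by protodeboronation, so that the ketone forms with low conversion. The fallback sets out from alkene acetate 8 and abandons the carbonylation. Olefin cross-metathesis of 8 with commercial oct-1-en-3-one (C=CC(=O)CCCCC) is run with the second-generation Grubbs catalyst, (H2IMes)(PCy3)Cl2Ru=CHPh, in CH2Cl2 at 40 °C. It should give the E-enone (R,E)-1-[3,5-bis(benzyloxy)phenyl]-8-oxotridec-6-en-2-yl acetate F1. Hydrogenation of the enone over 10% Pd/C in EtOAc then saturates the C6–C7 double bond and removes both benzyl groups in one operation, so the fallback comes back to the route at target 13.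

Step 1. Halide-mediated opening and reclosure of the chloro-epoxide may erode the enantiopurity, premature ring closure may lead to double arylation, and Wurtz-type homocoupling may consume the electron-rich aryl bromide during Grignard formation. The fallback sets out from aryl bromide 1 and sets the stereocentre by resolution instead of from the chiral pool. Stille coupling of 1 with allyltributylstannane (Pd(PPh3)4, toluene, 100 °C) should give 1-allyl-3,5-bis(benzyloxy)benzene F2. Epoxidation with mCPBA (NaHCO3, CH2Cl2, 0 °C) should give racemic 2-[3,5-bis(benzyloxy)benzyl]oxirane F3. Hydrolytic kinetic resolution of the racemic epoxide uses 0.55 equiv of water and the chiral (salen)Co(OAc) complex of trivalent cobalt (salen = N,N'-bis(3,5-di-tert-butylsalicylidene)cyclohexane-1,2-diamine). The antipode of the catalyst that hydrolyses the (R)-epoxide is chosen, to be assigned in a trial run. This should leave (S)-epoxide 5, where the route is rejoined.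

Step 3. Magnesium bromide may open the epoxide to a bromohydrin, or alkyl transfer may be slow, in competition with the copper-catalysed delivery of the butenyl group. The fallback sets out from Grignard reagent 6 and reverses the order of the two epoxide openings, which requires the mirror-image C3 unit, commercial (R)-epichlorohydrin (ClC[C@H]1CO1). CuI-catalysed opening of this epoxide by 6 should give (R)-1-chlorohept-6-en-2-ol F4. NaOH then closes it to (R)-2-(pent-4-en-1-yl)oxirane F5. CuI-catalysed opening of this simple alkyl epoxide by arylmagnesium bromide 3 (made from 1 as in step 1) should give alcohol 7, where the route is rejoined.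

**Further compounds**
F1 | step 6 | (R,E)-1-[3,5-bis(benzyloxy)phenyl]-8-oxotridec-6-en-2-yl acetate | CCCCCC(=O)/C=C/CCC[C@H](Cc1cc(OCc2ccccc2)cc(OCc2ccccc2)c1)OC(C)=O
F2 | step 1 | 1-allyl-3,5-bis(benzyloxy)benzene | C=CCc1cc(OCc2ccccc2)cc(OCc2ccccc2)c1
F3 | step 1 | racemic 2-[3,5-bis(benzyloxy)benzyl]oxirane | C1OC1Cc2cc(OCc3ccccc3)cc(OCc3ccccc3)c2
F4 | step 3 | (R)-1-chlorohept-6-en-2-ol | ClC[C@H](O)CCCC=C
F5 | step 3 | (R)-2-(pent-4-en-1-yl)oxirane | C1[C@H](O1)CCCC=C
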